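**Retrosynthetic overview**
1. Target ⇒ its aryl tosylate (S–O cleavage) ⇒ tetrabromo-diamine (double hydrodediazoniation). Each ring carries one NH2, para to OMe or OTs, as a traceless director whose two ortho sites are the four C–Br positions.
2. Tetrabromo-diamine ⇒ diamine (four aromatic brominations) ⇒ 2-(2-methoxy-5-nitrophenoxy)-4-nitrophenol (tosylation, then hydrogenation).
3. Key disconnection: ring B of that nitrophenol is opened into 1-(2-methoxy-5-nitrophenoxy)propan-2-one and sodium nitromalonaldehyde. In the forward sense this is an intermolecular aldol condensation, then a ring-closing aldol and aromatisation.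
4. The ketone ⇒ 2-methoxy-5-nitrophenol + chloroacetone, so the oxygen bridge is made as a simple Williamson ether. The nitromalonaldehyde salt ⇒ mucobromic acid + NaNO2.
5. Ring order: ring A (methoxy ring) is bought intact. Ring B (phenol ring) is the only ring formed, in step 3.

Assumption: the target has no stereocentre and its diaryl ether axis rotates freely at room temperature. It is therefore one achiral compound, and no step has to control configuration.
Handling note: sodium nitromalonaldehyde is impact- and heat-sensitive. Make it in small batches, never grind it, and never dry it hot.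

**Step 1**
Reactants: 1 mucobromic acid ((Z)-2,3-dibromo-4-oxobut-2-enoic acid)
Product: 2 sodium nitromalonaldehyde monohydrate
Conditions: NaNO2 (3.7 equiv), H2O–EtOH, 54 °C, 1.5 h; cool to 0 °C, filter, recrystallise from aq EtOH
Reagents that add atoms: sodium nitrite [Na+].[O-]N=O; water O
Why: Nitrite replaces the vinylic bromides by conjugate addition–elimination (one C–N bond, one C–O bond after hydrolysis) and the resulting acid decarboxylates, a long-proven preparation whose delocalised enolate salt crystallises from the cold mixture in about 35–40% yield.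

**Step 2**
Reactants: 3 2-methoxy-5-nitrophenol (5-nitroguaiacol); 4 chloroacetone
Product: 5 1-(2-methoxy-5-nitrophenoxy)propan-2-one
Conditions: K2CO3 (1.5 equiv), acetone, reflux, 6 h
Reagents that add atoms: none
Why: Williamson ether synthesis, in which K2CO3 fully deprotonates the acidic nitrophenol and the phenoxide displaces chloride from the highly SN2-active α-chloroketone, so the oxygen bridge of the later diaryl ether is made without metal catalysis.

**Step 3**
Reactants: 5 1-(2-methoxy-5-nitrophenoxy)propan-2-one; 2 sodium nitromalonaldehyde monohydrate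
Product: 8 2-(2-methoxy-5-nitrophenoxy)-4-nitrophenol, via acyclic enone aldehyde 6 (not isolated), via cyclic aldol 7 (not isolated)
Conditions: 2 (1.2 equiv), NaOH (1.5 equiv), EtOH–H2O 1:1, 0 °C to rt, 48 h; then 2 M HCl to pH 2
Reagents that add atoms: none
Why: Crossed aldol condensation used as a benzannulation, in which the enolate of 5 adds to one formyl group of 2 (which cannot self-condense) to forge the first ring B C–C bond between the two fragments, the other α-carbon closes the ring on the second formyl group, and loss of two waters plus tautomerisation drains everything into the 4-nitrophenolate, so that only one arene isomer is possible because both α-carbons of 5 end up bonded, and no stereocentre survives.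

**Step 4**
Reactants: 8 2-(2-methoxy-5-nitrophenoxy)-4-nitrophenol
Product: 9 2-(2-methoxy-5-nitrophenoxy)-4-nitrophenyl 4-methylbenzenesulfonate
Conditions: TsCl (1.2 equiv), Et3N (1.5 equiv), DMAP (5 mol%), CH2Cl2, 0 °C to rt
Reagents that add atoms: 4-methylbenzenesulfonyl chloride Cc1ccc(cc1)S(=O)(=O)Cl
Why: Sulfonylation of the phenol gives a tosylate that keeps ring B from being oxidised to a quinone imine after nitro reduction, resists bromonium sources and strong acid, and makes this oxygen a weaker donor than nitrogen so that the amine alone steers the bromination.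

**Step 5**
Reactants: 9 2-(2-methoxy-5-nitrophenoxy)-4-nitrophenyl 4-methylbenzenesulfonate
Product: 10 4-amino-2-(5-amino-2-methoxyphenoxy)phenyl 4-methylbenzenesulfonate
Conditions: H2 (1 atm), 10% Pd/C, EtOAc–EtOH, rt; filter under N2 and use promptly
Reagents that add atoms: none
Why: Catalytic hydrogenation reduces both nitro groups cleanly because no halogen or benzyl group is present yet, and aryl sulfonates and aryl ethers are inert to Pd/C under one atmosphere of H2.

**Step 6**
Reactants: 10 4-amino-2-(5-amino-2-methoxyphenoxy)phenyl 4-methylbenzenesulfonate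
Product: 11 4-amino-2-(3-amino-2,4-dibromo-6-methoxyphenoxy)-3,5-dibromophenyl 4-methylbenzenesulfonate
Conditions: NBS (4.1 equiv, portionwise), MeCN, −10 °C to rt, dark
Reagents that add atoms: N-bromosuccinimide O=C1CCC(=O)N1Br
Why: Electrophilic aromatic bromination under amine control, in which the position para to each NH2 is blocked (OMe or OTs), so the two ortho positions, which are also ortho and para to the bridging oxygen, take up exactly two bromines per ring while the tosyl ring and the sites meta to nitrogen stay untouched at this stoichiometry.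

**Step 7**
Reactants: 11 4-amino-2-(3-amino-2,4-dibromo-6-methoxyphenoxy)-3,5-dibromophenyl 4-methylbenzenesulfonate
Product: 13 3,5-dibromo-2-(2,4-dibromo-6-methoxyphenoxy)phenyl 4-methylbenzenesulfonate, via bis-diazonium hydrogensulfate 12 (not isolated)
Conditions: NaNO2 (2.4 equiv) in conc. H2SO4, add 11 in AcOH, 0–5 °C, 1 h; then 50% aq H3PO2 (20 equiv), Cu2O (5 mol%), 0 °C to rt, 16 h
Reagents that add atoms: none
Why: Diazotisation with nitrosylsulfuric acid (needed for weakly basic 2,6-dibromoanilines) followed by hydrodediazoniation with H3PO2 replaces both diazonium groups by H through an aryl radical chain, the chloride-free medium prevents halogen exchange at the activated ortho bromines, and OMe, OTs and C–Br are inert.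

**Step 8**
Reactants: 13 3,5-dibromo-2-(2,4-dibromo-6-methoxyphenoxy)phenyl 4-methylbenzenesulfonate
Product: 14 3,5-dibromo-2-(2,4-dibromo-6-methoxyphenoxy)phenol (target)
Conditions: 2 M aq NaOH (10 equiv), 1,4-dioxane, 80 °C, 6 h; then 1 M HCl
Reagents that add atoms: none
Why: Saponification of the aryl sulfonate by hydroxide attack at sulfur (S–O cleavage, with the dibromophenoxide as a good leaving group), in which the alcohol-free medium avoids alkyl tosylate formation and therefore O-alkylation, and the unactivated C–Br bonds and the methyl ether survive at 80 °C.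

**Compound list**
1 | mucobromic acid, (Z)-2,3-dibromo-4-oxobut-2-enoic acid | O=C/C(Br)=C(Br)\C(=O)O | starting material
2 | sodium nitromalonaldehyde monohydrate | [Na+].[O-]C=C(C=O)[N+](=O)[O-].O | intermediate
3 | 2-methoxy-5-nitrophenol | COc1ccc(cc1O)[N+](=O)[O-] | starting material
4 | chloroacetone | CC(=O)CCl | starting material
5 | 1-(2-methoxy-5-nitrophenoxy)propan-2-one | COc1ccc(cc1OCC(C)=O)[N+](=O)[O-] | intermediate
6 | 4-(2-methoxy-5-nitrophenoxy)-2-nitro-5-oxohex-3-enal (alkene geometry and acidic CH centre labile in base, not defined) | COc1ccc(cc1OC(=CC(C=O)[N+](=O)[O-])C(C)=O)[N+](=O)[O-] | intermediate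
7 | 5-hydroxy-2-(2-methoxy-5-nitrophenoxy)-4-nitrocyclohex-2-en-1-one (transient diastereomer mixture) | COc1ccc(cc1OC1=CC(C(O)CC1=O)[N+](=O)[O-])[N+](=O)[O-] | intermediate
8 | 2-(2-methoxy-5-nitrophenoxy)-4-nitrophenol | COc1ccc(cc1Oc1cc(ccc1O)[N+](=O)[O-])[N+](=O)[O-] | intermediate
9 | 2-(2-methoxy-5-nitrophenoxy)-4-nitrophenyl 4-methylbenzenesulfonate | COc1ccc(cc1Oc1cc(ccc1OS(=O)(=O)c1ccc(C)cc1)[N+](=O)[O-])[N+](=O)[O-] | intermediate
10 | 4-amino-2-(5-amino-2-methoxyphenoxy)phenyl 4-methylbenzenesulfonate | COc1ccc(N)cc1Oc1cc(N)ccc1OS(=O)(=O)c1ccc(C)cc1 | intermediate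
11 | 4-amino-2-(3-amino-2,4-dibromo-6-methoxyphenoxy)-3,5-dibromophenyl 4-methylbenzenesulfonate | COc1cc(Br)c(N)c(Br)c1Oc1c(Br)c(N)c(Br)cc1OS(=O)(=O)c1ccc(C)cc1 | intermediate
12 | bis-diazonium bis(hydrogensulfate) of 11 | COc1cc(Br)c([N+]#N)c(Br)c1Oc1c(Br)c([N+]#N)c(Br)cc1OS(=O)(=O)c1ccc(C)cc1.OS(=O)(=O)[O-].OS(=O)(=O)[O-] | intermediate
13 | 3,5-dibromo-2-(2,4-dibromo-6-methoxyphenoxy)phenyl 4-methylbenzenesulfonate | COc1cc(Br)cc(Br)c1Oc1c(Br)cc(Br)cc1OS(=O)(=O)c1ccc(C)cc1 | intermediate
14 | 3,5-dibromo-2-(2,4-dibromo-6-methoxyphenoxy)phenol | COc1cc(Br)cc(Br)c1Oc1c(O)cc(Br)cc1Br | target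

**Totals**
Total step count: 8.
Longest linear sequence: 7 steps (steps 2–8 from 3 and 4). The branch from 1 through step 1 joins at step 3 and is also 7 steps long.

**Three steps most likely to fail**

Step 3 (aldol benzannulation). The risks are self-condensation of 5, a slow reaction of the delocalised dialdehyde anion, and a modest yield. The fallback sets out from 3 and comes back at 8. Ring B is bought instead of built, and the bridge is made by a copper-catalysed Ullmann ether coupling. Purchased 2-bromo-4-nitrophenol F1 is benzylated (BnBr, K2CO3, DMF, rt) to 1-(benzyloxy)-2-bromo-4-nitrobenzene F2. This is coupled with phenol 3 (CuCl 0.5 equiv, 2,2,6,6-tetramethylheptane-3,5-dione 0.25 equiv, Cs2CO3, NMP, 120 °C) to give 1-(benzyloxy)-2-(2-methoxy-5-nitrophenoxy)-4-nitrobenzene F3. BCl3 with pentamethylbenzene (CH2Cl2, −78 to 0 °C) then removes the benzyl group without touching the methyl ether and delivers 8.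

Step 6 (fourfold bromination). The risks are oxidation of the anisidine-type ring A by NBS and incomplete reaction at the crowded sites next to the bridge. The fallback sets out from 4, uses 2 again, and comes back at 13. Ring A brings its bromines along, so only the less oxidisable ring B needs an aniline-directed bromination.
- Purchased 4-bromo-2-methoxyphenol F4 is brominated ortho to OH by the amine-mediated method (NBS 1.0 equiv, iPr2NH 10 mol%, CH2Cl2) to 2,4-dibromo-6-methoxyphenol F5.
- F5 is alkylated with 4 (K2CO3, acetone, reflux) to 1-(2,4-dibromo-6-methoxyphenoxy)propan-2-one F6.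
- Aldol condensation with 2 as in step 3 runs through 4-(2,4-dibromo-6-methoxyphenoxy)-2-nitro-5-oxohex-3-enal F7 and 2-(2,4-dibromo-6-methoxyphenoxy)-5-hydroxy-4-nitrocyclohex-2-en-1-one F8. It ends at 2-(2,4-dibromo-6-methoxyphenoxy)-4-nitrophenol F9.
- Tosylation gives 2-(2,4-dibromo-6-methoxyphenoxy)-4-nitrophenyl 4-methylbenzenesulfonate F10.
- Fe powder with NH4Cl (EtOH–H2O, 80 °C, C–Br safe) gives 4-amino-2-(2,4-dibromo-6-methoxyphenoxy)phenyl 4-methylbenzenesulfonate F11.
- NBS (2.05 equiv, MeCN, 0 °C) gives 4-amino-3,5-dibromo-2-(2,4-dibromo-6-methoxyphenoxy)phenyl 4-methylbenzenesulfonate F12.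
- Diazotisation to the mono-diazonium hydrogensulfate F13 and H3PO2 reduction, as in step 7, give 13.

Step 7 (double deamination). The risk is that the H3PO2 reduction of the bis-diazonium salt is incomplete or gives phenol and azo by-products. The fallback sets out from 11 and comes back at 13. Nitrogen is first exchanged for iodine, and the iodine is then removed chemoselectively. Salt 12, made as in step 7, is poured into aq KI (0 °C to rt) to give 3,5-dibromo-2-(2,4-dibromo-3-iodo-6-methoxyphenoxy)-4-iodophenyl 4-methylbenzenesulfonate F14. iPrMgCl·LiCl (2.2 equiv, THF, −40 °C) exchanges only the two C–I bonds, giving the bis(arylmagnesium chloride) F15. This is quenched cold with MeOH, before any aryne formation, to give 13.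

**Further compounds**
F1 | step 3 | 2-bromo-4-nitrophenol (purchased) | Oc1ccc(cc1Br)[N+](=O)[O-]
F2 | step 3 | 1-(benzyloxy)-2-bromo-4-nitrobenzene | O=[N+]([O-])c1ccc(OCc2ccccc2)c(Br)c1
F3 | step 3 | 1-(benzyloxy)-2-(2-methoxy-5-nitrophenoxy)-4-nitrobenzene | COc1ccc(cc1Oc1cc(ccc1OCc1ccccc1)[N+](=O)[O-])[N+](=O)[O-]
F4 | step 6 | 4-bromo-2-methoxyphenol (purchased) | COc1cc(Br)ccc1O
F5 | step 6 | 2,4-dibromo-6-methoxyphenol | COc1cc(Br)cc(Br)c1O
F6 | step 6 | 1-(2,4-dibromo-6-methoxyphenoxy)propan-2-one | COc1cc(Br)cc(Br)c1OCC(C)=O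
F7 | step 6 | 4-(2,4-dibromo-6-methoxyphenoxy)-2-nitro-5-oxohex-3-enal (not isolated) | COc1cc(Br)cc(Br)c1OC(=CC(C=O)[N+](=O)[O-])C(C)=O
F8 | step 6 | 2-(2,4-dibromo-6-methoxyphenoxy)-5-hydroxy-4-nitrocyclohex-2-en-1-one (not isolated) | COc1cc(Br)cc(Br)c1OC1=CC(C(O)CC1=O)[N+](=O)[O-]
F9 | step 6 | 2-(2,4-dibromo-6-methoxyphenoxy)-4-nitrophenol | COc1cc(Br)cc(Br)c1Oc1cc(ccc1O)[N+](=O)[O-]
F10 | step 6 | 2-(2,4-dibromo-6-methoxyphenoxy)-4-nitrophenyl 4-methylbenzenesulfonate | COc1cc(Br)cc(Br)c1Oc1cc(ccc1OS(=O)(=O)c1ccc(C)cc1)[N+](=O)[O-]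
F11 | step 6 | 4-amino-2-(2,4-dibromo-6-methoxyphenoxy)phenyl 4-methylbenzenesulfonate | COc1cc(Br)cc(Br)c1Oc1cc(N)ccc1OS(=O)(=O)c1ccc(C)cc1
F12 | step 6 | 4-amino-3,5-dibromo-2-(2,4-dibromo-6-methoxyphenoxy)phenyl 4-methylbenzenesulfonate | COc1cc(Br)cc(Br)c1Oc1c(Br)c(N)c(Br)cc1OS(=O)(=O)c1ccc(C)cc1
F13 | step 6 | mono-diazonium hydrogensulfate of F12 (not isolated) | COc1cc(Br)cc(Br)c1Oc1c(Br)c([N+]#N)c(Br)cc1OS(=O)(=O)c1ccc(C)cc1.OS(=O)(=O)[O-]
F14 | step 7 | 3,5-dibromo-2-(2,4-dibromo-3-iodo-6-methoxyphenoxy)-4-iodophenyl 4-methylbenzenesulfonate | COc1cc(Br)c(I)c(Br)c1Oc1c(Br)c(I)c(Br)cc1OS(=O)(=O)c1ccc(C)cc1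
F15 | step 7 | bis(arylmagnesium chloride) from F14 (not isolated) | COc1cc(Br)c([Mg]Cl)c(Br)c1Oc1c(Br)c([Mg]Cl)c(Br)cc1OS(=O)(=O)c1ccc(C)cc1
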